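Late in the beta run E stands at 4.1% while 82.9% of X remains, so I book the missing 13.0% as Q, a pseudo-first-order loss of 0.0237 min⁻¹.

| setting | eta | beta | flask |
|---|---|---|---|
| X | 0.10 M | 0.10 M | 0.10 M |
| Z | 1 mM | 1 mM | 1.0 mM |
| G | 0.65 mM | 2.6 mM | 1.3 mM |
| remark | run made earlier | run made earlier |  |
| time |  |  | 5.0 min |

| run | time / min | E / % | X / % |
|---|---|---|---|
| eta | 0.833 | 11.5 | 85.5 |
| eta | 1.50 | 29.7 | 67.7 |
| eta | 2.50 | 52.9 | 44.0 |
| eta | 3.00 | 61.9 | 32.8 |
| eta | 4.00 | 77.5 | 19.7 |
| eta | 5.00 | 83.5 | 10.3 |
| eta | 6.00 | 89.2 | 5.8 |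
| beta | 0.500 | 1.9 | 98.4 |
| beta | 0.667 | 0.8 | 96.9 |
| beta | 1.00 | 0.3 | 96.1 |
| beta | 1.50 | 2.7 | 95.7 |
| beta | 2.50 | 1.6 | 91.1 |
| beta | 4.00 | 2.3 | 86.9 |
| beta | 6.00 | 4.1 | 82.9 |

(each reading ± 1 percentage point)

- whether the average number of monomer units in a chain (chains begun, living or dead) reaches 800 by 5.0 min (yes / no)
- average number of monomer units in a chain (chains begun, living or dead) at 5.0 min

- the average divides the monomer in chains by the number of chains begun, living and dead together
- the numbers in the tables scatter by 1 percentage point (one standard deviation)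
- reactions considered so far: Z + G -> D; X + Z -> J + E; X + J -> E + J; X -> Q
- the earlier runs do not show the number of chains; that part of a forecast is a guess

My flask resembles beta and not eta: in both, G exceeds Z, and I take the chains that escape G to begin at the start. Their length is then a rate constant times the area under c_X, however many chains there are. So I expect beta and the flask to part in the number of chains, and I scale that number by ln(c_G/(c_G − c_Z)), which gives my flask 3.02 times beta's count.

The eta run gives the constant. There G leaves 0.350 mM of Z, which becomes chains gradually. With Q subtracted, ln c_X has dropped by 0.137 at 0.833 min and slopes at 0.555 min⁻¹ late, and the area under X is 2.53 min. Twice that drop over the squared time is the starting curvature, and multiplied by the area it makes a rate of 0.997 min⁻¹. If Z decays exponentially in that area, these give an exponent of 1.31. So I read 2180 M⁻¹ min⁻¹, with the scatter of the readings, for the length clock, the units a living chain adds per minute and per unit of c_X.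

For my flask, Q plus 3.02 times beta's E rate gives a loss of 0.0463 min⁻¹, an area of 4.46 min, and a length of 973, above 800.

The forecast says no at 700, on the ground that “The DP does not depend on J”, and my figure differs from it.

The flask gives 980 at 5.0 min, so the answer is yes.

    Z + G → D (k = 1100 M⁻¹ s⁻¹)
    X + Z → J + E (k = 0.0870 M⁻¹ s⁻¹)
    X + J → E + J, rate k3*[J]*[X] (k = 37.0 M⁻¹ s⁻¹)
    X → Q (k = 3.90 × 10⁻⁴ s⁻¹)

The length passes 800 at 3.99 min, when 17.5% of X has reacted. In the beta run at 6.00 min, the length clock gives 1200 units per chain, and the E reading, with its scatter, then gives chains begun of 3.43 × 10⁻⁶ M.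

All runs are calculated for an exercise; noise was put on by code.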